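**Retrosynthetic overview**
- The palmitate is attached last, by Mitsunobu esterification of the only aliphatic hydroxyl of a diaryl ether triol.
- Ring A rests on one feature: its C3 (OMe) and C5 (OH) oxygens are the two carbonyls of a cyclohexane-1,3-dione, in which C6 carries the ring B aryloxy group and C1 the oxymethyl group. Iodine in methanol aromatises this dione and methylates the C3 oxygen.
- The dione is cut at C6–C1 (Michael) and C4–C3 (Claisen) into an aryloxyacetone (C4, C5, C6 and the ether oxygen) and a 4-silyloxybut-2-enoate (C1, C2, C3 and the CH2O carbon).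
- Ring B is bought as orcinol; the diaryl ether oxygen comes from a simple phenol alkylation with chloroacetone. Ring A is the only ring formed.
- The ring B phenol travels as a benzyl ether and the oxymethyl oxygen as a TBS ether.

Key step: step 4

Remark on stereochemistry: the two stereocentres formed in step 4 (C6 and C1 of the future ring A) are not controlled and disappear in step 5; the target has no stereocentre, so 8, 9 and 10 are racemic diastereomer mixtures.

Remark on protecting groups: the oxymethyl group is silylated and not benzylated, because once ring A is aromatic that carbon is benzylic and hydrogenolysis of such a dibenzylic ether could cut either C–O bond. The ring B phenol is benzylated so that no phenoxide consumes base or acts as a nucleophile in step 4.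

**Step 1**
Reactants: 1 orcinol
Product: 2 3-(benzyloxy)-5-methylphenol
Conditions: 1 (3 equiv), BnBr (1 equiv), K2CO3 (1.1 equiv), acetone, reflux; excess 1 recovered
Reagents that add atoms: benzyl bromide, BrCc1ccccc1
Why: Williamson etherification of one of two equivalent phenols; the excess of diol should keep dibenzylation low, and the mono-ether is separated by chromatography.

**Step 2**
Reactants: 2 3-(benzyloxy)-5-methylphenol; 3 chloroacetone
Product: 4 1-(3-(benzyloxy)-5-methylphenoxy)propan-2-one
Conditions: 3 (1.2 equiv), K2CO3, KI (cat.), acetone, reflux
Reagents that add atoms: none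
Why: Williamson alkylation of the phenoxide by an α-chloro ketone, assisted by in situ Finkelstein exchange, installs the future ring A–O–ring B oxygen without any arylation chemistry.

**Step 3**
Reactants: 5 (tert-butyldimethylsilyloxy)acetaldehyde; 6 trimethyl phosphonoacetate
Product: 7 methyl (E)-4-((tert-butyldimethylsilyl)oxy)but-2-enoate
Conditions: NaH, THF, 0 °C to rt
Reagents that add atoms: none
Why: Horner–Wadsworth–Emmons olefination should give the (E)-enoate; the alkene geometry is of no consequence, since it is lost in the Michael step.

**Step 4**
Reactants: 4 1-(3-(benzyloxy)-5-methylphenoxy)propan-2-one; 7 methyl (E)-4-((tert-butyldimethylsilyl)oxy)but-2-enoate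
Product: 9 4-(3-(benzyloxy)-5-methylphenoxy)-5-(((tert-butyldimethylsilyl)oxy)methyl)cyclohexane-1,3-dione (racemic, cis/trans mixture), via keto ester 8 (not isolated)
Conditions: KOtBu (2.1 equiv), THF, −10 °C, then 7 added slowly, to rt; AcOH quench
Reagents that add atoms: none
Why: KOtBu equilibrates the enolates of 4, and the more stabilised one, at the aryloxy-bearing CH2, adds to the β-carbon (C1) of enoate 7 to form C6–C1 (Michael addition); proton transfer in adduct 8 gives the methyl ketone enolate, whose C4 attacks the ester carbonyl C3 with loss of methoxide (Claisen condensation), and deprotonation of the 1,3-dione formed makes the sequence irreversible. The closest known reaction type is the consecutive Michael–Claisen synthesis of 4-substituted cyclohexane-1,3-diones from substituted acetones and α,β-unsaturated esters, a relative of the classical acetoacetate–crotonate route to dihydroresorcinols. Ring A is closed in a 6-(enolexo)-exo-trig mode. The two new stereocentres (C6 and C1) are not controlled beyond the thermodynamic preference for the trans isomer reached through the epimerisable C6–H, and both are destroyed in step 5. The step needs the Michael addition to occur at the aryloxy-bearing carbon and not at the methyl group; the inductive acidification of that position by the ether oxygen under equilibrating base is expected to secure this, and the benzyl ether on ring B keeps a phenoxide from competing. No carbanion in 8 or 9 sits β to the aryloxy or silyloxy oxygen, so neither group can be expelled by an E1cB process.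

**Step 5**
Reactants: 9 4-(3-(benzyloxy)-5-methylphenoxy)-5-(((tert-butyldimethylsilyl)oxy)methyl)cyclohexane-1,3-dione
Product: 11 2-(3-(benzyloxy)-5-methylphenoxy)-3-(hydroxymethyl)-5-methoxyphenol, via enol ether 10 (not isolated)
Conditions: I2 (1.2 equiv), MeOH, reflux; aq Na2S2O3 work-up
Reagents that add atoms: methanol, CO
Why: Iodine–methanol aromatisation of a cyclohexane-1,3-dione: acid-catalysed enol etherification should occur at the less hindered C3 carbonyl (remote from the aryloxy-bearing C6) to give 10, iodination α to the remaining C5 ketone and loss of HI give a dienone that tautomerises to the C5 phenol, and the HI formed removes the primary TBS ether by methanolysis, iodine in methanol being a known desilylation medium.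

**Step 6**
Reactants: 11 2-(3-(benzyloxy)-5-methylphenoxy)-3-(hydroxymethyl)-5-methoxyphenol
Product: 12 3-(hydroxymethyl)-2-(3-hydroxy-5-methylphenoxy)-5-methoxyphenol
Conditions: H2 (1 atm), 10% Pd/C, EtOAc, rt; stopped at full conversion
Reagents that add atoms: none
Why: Catalytic hydrogenolysis cleaves an aryl benzyl ether quickly under neutral conditions, whereas the free benzylic alcohol and the diaryl ether are reduced far more slowly.

**Step 7**
Reactants: 12 3-(hydroxymethyl)-2-(3-hydroxy-5-methylphenoxy)-5-methoxyphenol; 13 palmitic acid
Product: 14 betaethrin H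
Conditions: 13 (1.1 equiv), PPh3, DIAD, THF, 0 °C to rt
Reagents that add atoms: none
Why: Mitsunobu esterification activates only the aliphatic alcohol as an alkoxyphosphonium ion and the carboxylic acid, far more acidic than the phenols, supplies the nucleophile, a chemoselectivity known for phenolic benzyl alcohols such as vanillyl alcohol; neither phenol is ortho or para to the CH2OH group, so no quinone methide can form.

**Compound list**
1 | orcinol (5-methylbenzene-1,3-diol) | Cc1cc(O)cc(O)c1 | starting material
2 | 3-(benzyloxy)-5-methylphenol | Cc1cc(O)cc(OCc2ccccc2)c1 | intermediate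
3 | chloroacetone | CC(=O)CCl | starting material
4 | 1-(3-(benzyloxy)-5-methylphenoxy)propan-2-one | CC(=O)COc1cc(C)cc(OCc2ccccc2)c1 | intermediate
5 | (tert-butyldimethylsilyloxy)acetaldehyde | O=CCO[Si](C)(C)C(C)(C)C | starting material
6 | trimethyl phosphonoacetate | COC(=O)CP(=O)(OC)OC | starting material
7 | methyl (E)-4-((tert-butyldimethylsilyl)oxy)but-2-enoate | COC(=O)/C=C/CO[Si](C)(C)C(C)(C)C | intermediate
8 | methyl 4-(3-(benzyloxy)-5-methylphenoxy)-3-(((tert-butyldimethylsilyl)oxy)methyl)-5-oxohexanoate, racemic diastereomer mixture, formed in the flask in step 4 | COC(=O)CC(CO[Si](C)(C)C(C)(C)C)C(Oc1cc(C)cc(OCc2ccccc2)c1)C(C)=O | intermediate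
9 | 4-(3-(benzyloxy)-5-methylphenoxy)-5-(((tert-butyldimethylsilyl)oxy)methyl)cyclohexane-1,3-dione, racemic diastereomer mixture | O=C1CC(=O)C(Oc2cc(C)cc(OCc3ccccc3)c2)C(CO[Si](C)(C)C(C)(C)C)C1 | intermediate
10 | 6-(3-(benzyloxy)-5-methylphenoxy)-5-(((tert-butyldimethylsilyl)oxy)methyl)-3-methoxycyclohex-2-en-1-one, racemic diastereomer mixture, formed in the flask in step 5 | COC1=CC(=O)C(Oc2cc(C)cc(OCc3ccccc3)c2)C(CO[Si](C)(C)C(C)(C)C)C1 | intermediate
11 | 2-(3-(benzyloxy)-5-methylphenoxy)-3-(hydroxymethyl)-5-methoxyphenol | OCc1cc(OC)cc(O)c1Oc1cc(C)cc(OCc2ccccc2)c1 | intermediate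
12 | 3-(hydroxymethyl)-2-(3-hydroxy-5-methylphenoxy)-5-methoxyphenol | OCc1cc(OC)cc(O)c1Oc1cc(C)cc(O)c1 | intermediate
13 | palmitic acid | CCCCCCCCCCCCCCCC(=O)O | starting material
14 | betaethrin H, 3-hydroxy-2-(3-hydroxy-5-methylphenoxy)-5-methoxybenzyl palmitate | CCCCCCCCCCCCCCCC(=O)OCc1cc(OC)cc(O)c1Oc1cc(C)cc(O)c1 | target

**Step count**
Total: 7 steps. Longest linear sequence: 6 steps (steps 1, 2, 4, 5, 6, 7); step 3 is a one-step side branch.

**Steps most likely to fail**

Step 4. The Michael addition may proceed through the methyl-side enolate, which after Claisen closure at the aryloxy carbon would give the isomeric 2-aryloxy dione. The ketone may also self-condense, or the base may isomerise the enoate by γ-deprotonation. The fallback keeps the same two bonds but activates the aryloxy carbon with an ester group, and runs from 2 back to 9. Phenol 2 is alkylated with methyl 2-chloroacetoacetate (K2CO3, acetone) to methyl 2-(3-(benzyloxy)-5-methylphenoxy)-3-oxobutanoate F1, whose only strongly acidic C–H is at the aryloxy carbon. Michael addition of F1 to 7 and Claisen closure from the acetyl methyl group (KOtBu, THF) would give methyl 1-(3-(benzyloxy)-5-methylphenoxy)-6-(((tert-butyldimethylsilyl)oxy)methyl)-2,4-dioxocyclohexane-1-carboxylate F2. Krapcho decarbomethoxylation (LiCl, wet DMSO, 130 °C) then returns to 9.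

Step 5. Enol ether formation may take place at the C5 instead of the C3 carbonyl, or at both, so that the wrong oxygen or both oxygens are methylated. The hot acidic medium may also cyclodehydrate the α-aryloxy ketone onto the electron-rich ring B, or solvolyse the benzylic alcohol once it is unmasked. The fallback separates the events and avoids hot HI, running from 9 back to 11. Enol ether 10 is made and isolated under mild conditions (HC(OMe)3, MeOH, PPTS cat., rt); the regioisomeric enol ether is separated and hydrolysed back to 9. Kinetic α'-deprotonation of 10 (LDA, THF, −78 °C) and trapping with PhSeBr would give 6-(3-(benzyloxy)-5-methylphenoxy)-5-(((tert-butyldimethylsilyl)oxy)methyl)-3-methoxy-6-(phenylselanyl)cyclohex-2-en-1-one F3. Oxidation (H2O2, pyridine, CH2Cl2, 0 °C) with selenoxide syn-elimination across C6–C1 and tautomerisation would give 2-(3-(benzyloxy)-5-methylphenoxy)-3-(((tert-butyldimethylsilyl)oxy)methyl)-5-methoxyphenol F4. TBAF buffered with AcOH (THF) then gives 11.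

Step 7. Chemoselectivity may be lost through acylation or benzylation of a phenol oxygen by the activated intermediates. The fallback is an enzymatic transesterification from 12 directly to 14: immobilised Candida antarctica lipase B (Novozym 435), vinyl palmitate, MTBE, 40 °C. Lipases of this type acylate primary alcohols and leave phenols untouched.

**Further compounds**
F1 | step 4 | methyl 2-(3-(benzyloxy)-5-methylphenoxy)-3-oxobutanoate | COC(=O)C(Oc1cc(C)cc(OCc2ccccc2)c1)C(C)=O
F2 | step 4 | methyl 1-(3-(benzyloxy)-5-methylphenoxy)-6-(((tert-butyldimethylsilyl)oxy)methyl)-2,4-dioxocyclohexane-1-carboxylate, racemic diastereomer mixture | COC(=O)C1(Oc2cc(C)cc(OCc3ccccc3)c2)C(=O)CC(=O)CC1CO[Si](C)(C)C(C)(C)C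
F3 | step 5 | 6-(3-(benzyloxy)-5-methylphenoxy)-5-(((tert-butyldimethylsilyl)oxy)methyl)-3-methoxy-6-(phenylselanyl)cyclohex-2-en-1-one, racemic diastereomer mixture | COC1=CC(=O)C(Oc2cc(C)cc(OCc3ccccc3)c2)([Se]c2ccccc2)C(CO[Si](C)(C)C(C)(C)C)C1
F4 | step 5 | 2-(3-(benzyloxy)-5-methylphenoxy)-3-(((tert-butyldimethylsilyl)oxy)methyl)-5-methoxyphenol | COc1cc(O)c(Oc2cc(C)cc(OCc3ccccc3)c2)c(CO[Si](C)(C)C(C)(C)C)c1
F0 | step 7 | none | none
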